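## Structural features

The target is a 1,2-dioxolane, a five-membered cyclic peroxide with ring atoms O1, O2, C3, C4 and C5. C3 and C5 are both fully substituted and are separated only by the C4 methylene. C3 carries a methyl group and a CH2CO2Me arm; C5 carries a methyl group and an unbranched fifteen-carbon chain. The chain holds a (7E,9E)-diene and, one methylene further out, a (12Z)-alkene, so chain carbon 11 is doubly allylic. The two stereocentres are (3R,5S), stand 1,3 to each other across the ring, and place the long chain trans to the acetate arm; neither bears hydrogen, so neither can be set by reduction or corrected by epimerisation. The fragile groups are the O–O bond (reductants, low-valent metals, strong nucleophiles), the skipped triene (autoxidation, migration into conjugation, attack by electrophiles) and the methyl ester. The real difficulty is C5, where the two carbon substituents differ only as methyl against a linear chain, together with its relative configuration to C3 and the need to keep the triene away from the electrophilic conditions of peroxide construction. The key step uses the fact that C5 with O1 and O2 is a methyl ketone at the peroxyketal oxidation level, while C4, C3, the C3 methyl and the CH2CO2Me arm are the carbon pattern of the 1,1-disubstituted alkene methyl 3-methylbut-3-enoate.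

## Logic of the disconnections

**17 to 11 and 14.** The single bond between the two alkenes of the conjugated diene (chain C8–C9, counted from the ring) is cut. This sp2–sp2 bond can be made with defined geometry at both ends under neutral, non-reducing conditions. Cutting here also keeps the diene and the skipped alkene, which would not survive a carbocationic step, out of everything earlier. 17 falls into 11, which carries only a terminal alkyne, and the seven-carbon piece 14. The forward step must hydrometallate the alkyne and couple with retention while sparing the O–O bond and the ester.

**14 to 13 to 12.** The iodoalkene carbon of 14 is removed as a one-carbon unit, leading to aldehyde 13 and then to the commercial alcohol 12, which already contains the Z alkene. The forward steps must oxidise without moving the β,γ-alkene into conjugation and must form the new C=C bond with E geometry.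

**11 to 8 and 9.** The bonds C4–C5 and O2–C3 are cut. This removes the ring, both stereocentres and two skeletal bonds in one operation, and 9 delivers the head group at its final oxidation state. C5 becomes the carbon of a peroxycarbenium ion, so 8 may be racemic: its ketal stereocentre is erased on ionisation. The forward step must select one face of a cation whose substituents are methyl and a linear chain, close the ring with the chain trans to the acetate arm, and capture the C3 cation before it loses a proton.

**8 to 7 to 5.** The O–Si bond is cut, then the peroxyketal carbon is traced back to the disubstituted alkene carbon of 5. Ozone supplies both peroxide oxygens and methanol the leaving group, so no concentrated hydrogen peroxide is needed. The forward step must consume the alkene without touching the terminal alkyne.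

**5 to 3 and 4, and 3 to 1 and 2.** The sp3–sp bond next to the alkyne is cut, then the bond between the allylic carbon and the chain. A one-step desymmetrising methylmetallation of a symmetrical α,ω-diyne would be shorter on paper. It was set aside because it can only give a statistical mixture of unreacted, mono- and bis-adduct, three hydrocarbons of almost equal polarity and volatility, and it needs a pyrophoric aluminium alkyl. The two cuts chosen give one constitution each: the 2-methylallyl unit of 1 is symmetric, and 2 has one reactive and one dormant halide. The cost is one more step.

## Other disconnections considered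

**Alternative 1:** The cut removes both exocyclic C–CH2 bonds at C3 and C5 of a symmetrical diester. It leads back to the cyclic bis-peroxyketal 3,5-dimethoxy-3,5-dimethyl-1,2-dioxolane A1 and two equivalents of the silyl ketene acetal 1-methoxy-1-(trimethylsilyloxy)ethene A2. In the forward step a silylated confined imidodiphosphorimidate would ionise one methoxy group of A1, A2 would add to the ring peroxycarbenium ion, and the same events would follow at the second ketal carbon. The product would be dimethyl 2,2'-[(3R,5R)-3,5-dimethyl-1,2-dioxolane-3,5-diyl]diacetate A3, formed without any ring closure.
- In its favour: A2 is the standard nucleophile of silylium imidodiphosphorimidate catalysis and far more nucleophilic than 9. No cation prone to proton loss is formed. The Lewis acid-promoted substitution of alkoxy dioxolanes by silyl ketene acetals is known in racemic form. The C2 symmetry would let the second substitution raise the enantiomeric purity by diverting the minor enantiomer to the meso compound. On nucleophile reactivity and closeness of precedent this alternative is the better of the two.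
- Against it: A3 has two identical arms, and one of them must become the fifteen-carbon triene chain. That needs mono-differentiation of the diester and a thirteen-carbon sp3 homologation next to a peroxide, with hydrogenation excluded. At least five or six steps would follow the key step, against one in the chosen plan.
- Comparison: both plans rest on enantiofacial control over a peroxycarbenium ion by a chiral anion, so on the central uncertainty they are equal. On structure the chosen plan is better, because its alkene partner already distinguishes the two arms. On step economy the chosen plan is clearly shorter.

**Alternative 2:** The cut removes both C–O bonds of the peroxide, C5–O1 and C3–O2. It leads back to the C2-symmetric bis-oxetane (2R,2'R)-2,2'-methylenebis(2-methyloxetane) A4 and hydrogen peroxide A5. In the forward step A5, activated by Me3SiOTf A6, would open one oxetane at its tertiary carbon with inversion. The hydroperoxy group so installed would open the second oxetane in a 5-exo closure, again with inversion, to give 2,2'-[(3S,5S)-3,5-dimethyl-1,2-dioxolane-3,5-diyl]di(ethan-1-ol) A7.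
- In its favour: both bond-forming events belong to known reaction types. The stereocentres would come from C–O stereocentres made by established asymmetric methods. One hydroxyethyl arm is already the acetate arm at a lower oxidation state. On precedent this alternative is the better one, since it needs no new method.
- Against it: ionisation of an oxetane at a tertiary carbon has carbocation character, so inversion may be incomplete. A second molecule of A5 can compete with the ring closure. A4 needs its own multi-step enantioselective synthesis of two tertiary ether centres. A7 again has two identical arms that must be differentiated, one oxidised and esterified, the other extended by thirteen carbons. Concentrated A5 is a handling hazard that the chosen plan avoids.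
- Comparison: the chosen plan is stereoconvergent from a racemic precursor and much shorter, but depends on one unprecedented step. Alternative 2 is stereospecific and precedented but requires enantiopure A4 and a long end game.

**Alternative 3:** The cut removes the O1–O2 bond itself. It leads back to the 1,3-bis(aminooxy) compound O,O'-[(3S,5S,12E,14E,17Z)-1-[(tert-butyldimethylsilyl)oxy]-3,5-dimethylicosa-12,14,17-triene-3,5-diyl]bis(hydroxylamine) A8. In the forward step PhI(OAc)2 A9 would oxidise A8 and join the two nitrogens into the seven-membered cyclic hyponitrite (5S,7S)-5-[2-(tert-butyldimethylsilyloxy)ethyl]-5,7-dimethyl-7-[(7E,9E,12Z)-pentadeca-7,9,12-trien-1-yl]-6,7-dihydro-5H-1,4,2,3-dioxadiazepine A10. Loss of N2 and O–O bond formation would then give tert-butyl{2-[(3S,5S)-3,5-dimethyl-5-[(7E,9E,12Z)-pentadeca-7,9,12-trien-1-yl]-1,2-dioxolan-3-yl]ethoxy}dimethylsilane A11.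
- In its favour: the peroxide would appear last, so the whole carbon skeleton could be built with reagents that a peroxide would not tolerate; on this point it is the better plan. Both stereocentres would be ordinary tertiary C–O centres whose bonds the key step does not touch, so it would be stereospecific.
- Against it: O-amination of two hindered tertiary alcohols is difficult. Extrusion of N2 passes through two tertiary alkoxyl radicals, which can undergo β-scission, abstract the doubly allylic hydrogens or add to the diene of the same molecule instead of recombining. A11 would still need desilylation, oxidation and esterification in the presence of both peroxide and triene.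
- Comparison: the key step is as unprecedented as that of the chosen plan, so the two are equal on that point. The chosen plan is better in that its reactive intermediate never meets the triene, and it is far shorter.

Key step: step 5

Remark: the sense of induction of the chiral anion cannot be predicted with confidence; both enantiomers of the catalyst are equally accessible, and the one that leads to (3R,5S)-11 is assumed. The structures of precursor, alkene partner, annulation product and target are mutually consistent (eight plus seven chain carbons, chain trans to the acetate arm); only the approach to the 2-methylalkene has been changed.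

## Route

Step 1
Reactants: 1 2-methylallylmagnesium chloride; 2 1-bromo-5-chloropentane
Product: 3 8-chloro-2-methyloct-1-ene
Conditions: 1 (1.2 equiv, THF solution), Li2CuCl4 (3 mol%), THF, −10 °C to rt
Reagents that add atoms: none
Why: Copper-catalysed Kochi-type sp3–sp3 coupling of an allylic Grignard reagent with a primary bromide; the C–Br bond reacts far faster than the C–Cl bond, and the symmetric 2-methylallyl unit makes attack at either terminus give the same product.

Step 2
Reactants: 3 8-chloro-2-methyloct-1-ene; 4 lithium acetylide ethylenediamine complex
Product: 5 2-methyldec-1-en-9-yne
Conditions: 4 (1.5 equiv), NaI (10 mol%), DMSO, 15 °C to rt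
Reagents that add atoms: none
Why: SN2 alkylation of an acetylide by a primary halide with iodide catalysis; the isolated alkene is inert, and the mild temperature should avoid base-induced migration of the triple bond.

Step 3
Reactants: 5 2-methyldec-1-en-9-yne
Product: 7 2-hydroperoxy-2-methoxydec-9-yne (racemic), via carbonyl oxide 6 (not isolated)
Conditions: O3/O2, CH2Cl2–MeOH (3:1), −78 °C, Sudan Red 7B end-point; N2 purge; no reductive work-up
Reagents that add atoms: ozone [O-][O+]=O; methanol CO
Why: Criegee ozonolysis with methanol trapping: the 1,1-disubstituted alkene should fragment to formaldehyde and the more substituted carbonyl oxide 6, which adds methanol to give the hydroperoxy ketal. The electron-richer alkene reacts with ozone much faster than the terminal alkyne, so dosing to the indicator end-point should leave the alkyne intact; the new stereocentre is uncontrolled and need not be controlled.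

Step 4
Reactants: 7 2-hydroperoxy-2-methoxydec-9-yne (racemic)
Product: 8 triethyl[(2-methoxydec-9-yn-2-yl)peroxy]silane (racemic)
Conditions: Et3SiCl, imidazole, CH2Cl2, 0 °C
Reagents that add atoms: chlorotriethylsilane CC[Si](Cl)(CC)CC
Why: O-silylation of a hydroperoxide under mild base; the chlorosilane with imidazole is preferred to a silyl triflate because no strong Lewis acid is present that could ionise the ketal early.

Step 5
Reactants: 8 triethyl[(2-methoxydec-9-yn-2-yl)peroxy]silane (racemic); 9 methyl 3-methylbut-3-enoate
Product: 11 methyl 2-[(3R,5S)-3,5-dimethyl-5-(oct-7-yn-1-yl)-1,2-dioxolan-3-yl]acetate, via silylperoxycarbenium ion 10 (not isolated)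
Conditions: imidodiphosphorimidate Brønsted acid (5 mol%; two 3,3'-diaryl-1,1'-bi-2-naphthol units, P=N–SO2CF3 groups, single enantiomer), 9 (5 equiv), toluene, −78 to −60 °C
Reagents that add atoms: none
Why: Proposed new method: the silylium ion of the ion pair Et3Si+ X*− (X*− is the chiral imidodiphosphorimidate anion, entered after a first proton-initiated turnover) abstracts methoxide from either enantiomer of 8, so both converge on the planar peroxycarbenium ion 10 paired with X*−; the closest known reactions are the racemic SnCl4- or TiCl4-promoted annulation of triethylsilylperoxy ketals with alkenes and silylium imidodiphosphorimidate catalysis of additions to oxocarbenium ions. The terminal CH2 of 9 adds to C5, forming C4–C5 and a tertiary cation at C3, which the silyl-bearing peroxy oxygen captures to form O2–C3. This closes the one ring, the 1,2-dioxolane, by a five-membered cation-capture closure in which no π bond is broken at the electrophilic carbon, so the exo/endo classification does not apply and no stereoelectronic barrier is expected. Loss of Et3Si+ from the resulting silyloxonium ion to X*− regenerates the carrier and should leave Et3SiOMe as the only by-product. C5 is set in the C–C bond-forming event by the confined anion, which must shield one face of 10 while telling the methyl group from the linear chain. C3 is set in the ring closure, where the arrangement with the long chain and the CH2CO2Me arm on opposite faces is the less crowded one and the anion is still paired with the cation. The step needs selectivity for the 1,1-disubstituted alkene over the terminal alkyne, secured by the much higher nucleophilicity of the alkene, and cation capture faster than proton loss, secured by the intramolecular peroxy oxygen, the low temperature and the non-basic anion.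

Step 6
Reactants: 12 (Z)-hex-3-en-1-ol
Product: 13 (Z)-hex-3-enal
Conditions: Dess–Martin periodinane, NaHCO3, CH2Cl2, 0 °C; cold work-up, used at once as a solution
Reagents that add atoms: none
Why: Dess–Martin oxidation under buffered, near-neutral conditions, which should keep the β,γ-alkene Z and out of conjugation; the volatile aldehyde is not stored.

Step 7
Reactants: 13 (Z)-hex-3-enal
Product: 14 (1E,4Z)-1-iodohepta-1,4-diene
Conditions: CrCl2 (6 equiv), CHI3 (2 equiv), 1,4-dioxane–THF (6:1), 0 °C to rt, dark
Reagents that add atoms: iodoform IC(I)I
Why: Takai olefination: the geminal dichromium species from iodoform and divalent chromium adds to the aldehyde and eliminates to the E iodoalkene, with the dioxane co-solvent used to raise E selectivity. The medium is neither acidic nor basic, so the skipped Z alkene should stay in place.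

Step 8
Reactants: 11 methyl 2-[(3R,5S)-3,5-dimethyl-5-(oct-7-yn-1-yl)-1,2-dioxolan-3-yl]acetate; 14 (1E,4Z)-1-iodohepta-1,4-diene
Product: 17 methyl 2-[(3R,5S)-3,5-dimethyl-5-[(7E,9E,12Z)-pentadeca-7,9,12-trien-1-yl]-1,2-dioxolan-3-yl]acetate (target), via alkenylzirconocene chloride 15 (not isolated), via alkenylzinc chloride 16 (not isolated)
Conditions: Cp2Zr(H)Cl (1.2 equiv), THF, 0 °C to rt, dark; ZnCl2 (1.3 equiv), 0 °C; 14 (1.2 equiv), Pd(PPh3)4 (5 mol%), rt
Reagents that add atoms: none
Why: Syn-hydrozirconation places zirconium at the alkyne terminus (E), transmetalation to zinc and Negishi coupling catalysed by zerovalent palladium proceed with retention at both sp2 carbons, which fixes 7E and 9E. Hydrometallation of a terminal alkyne is faster than attack on the methyl ester, and the di-tertiary dialkyl peroxide has no α-hydrogen and is sterically shielded, a peroxide class that tolerates palladium-catalysed coupling; both ring stereocentres are remote and untouched.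

## Compound list

1 | 2-methylallylmagnesium chloride | C=C(C)C[Mg]Cl | starting material
2 | 1-bromo-5-chloropentane | ClCCCCCBr | starting material
3 | 8-chloro-2-methyloct-1-ene | C=C(C)CCCCCCCl | intermediate
4 | lithium acetylide ethylenediamine complex | [Li+].[C-]#C.NCCN | starting material
5 | 2-methyldec-1-en-9-yne | C=C(C)CCCCCCC#C | intermediate
6 | carbonyl oxide of dec-9-yn-2-one | C#CCCCCCCC(C)=[O+][O-] | intermediate
7 | 2-hydroperoxy-2-methoxydec-9-yne, racemic | C#CCCCCCCC(C)(OC)OO | intermediate
8 | triethyl[(2-methoxydec-9-yn-2-yl)peroxy]silane, racemic (methyl triethylsilylperoxy ketal of dec-9-yn-2-one) | C#CCCCCCCC(C)(OC)OO[Si](CC)(CC)CC | intermediate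
9 | methyl 3-methylbut-3-enoate | C=C(C)CC(=O)OC | starting material
10 | triethylsilylperoxycarbenium ion of dec-9-yn-2-one (paired with the catalyst anion) | C#CCCCCCCC(C)=[O+]O[Si](CC)(CC)CC | intermediate
11 | methyl 2-[(3R,5S)-3,5-dimethyl-5-(oct-7-yn-1-yl)-1,2-dioxolan-3-yl]acetate | C#CCCCCCC[C@@]1(C)C[C@](C)(CC(=O)OC)OO1 | intermediate
12 | (Z)-hex-3-en-1-ol | CC/C=C\CCO | starting material
13 | (Z)-hex-3-enal | CC/C=C\CC=O | intermediate
14 | (1E,4Z)-1-iodohepta-1,4-diene | CC/C=C\C/C=C/I | intermediate
15 | (E)-alkenylzirconocene chloride from 11 (zirconium on the chain terminus) | Cl[Zr](C1C=CC=C1)(C1C=CC=C1)/C=C/CCCCCC[C@@]1(C)C[C@](C)(CC(=O)OC)OO1 | intermediate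
16 | (E)-alkenylzinc chloride from 15 | Cl[Zn]/C=C/CCCCCC[C@@]1(C)C[C@](C)(CC(=O)OC)OO1 | intermediate
17 | methyl 2-[(3R,5S)-3,5-dimethyl-5-[(7E,9E,12Z)-pentadeca-7,9,12-trien-1-yl]-1,2-dioxolan-3-yl]acetate | CC/C=C\C/C=C/C=C/CCCCCC[C@@]1(C)C[C@](C)(CC(=O)OC)OO1 | target

## Step count and risk assessment

Total step count: 8. Longest linear sequence: 6 (steps 1, 2, 3, 4, 5 and 8); steps 6 and 7 form a two-step branch that joins at step 8.

**Step 5 (key step).** The most likely failures are:
- insufficient facial discrimination, because the anion pocket must tell methyl from a linear chain on the cation;
- weak control of the relative configuration in the ring closure, since the intrinsic steric preference is small;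
- proton loss from the C3 cation toward the conjugated ester;
- slow addition of the inductively deactivated alkene, which would give the peroxycarbenium ion time to rearrange by a 1,2-shift to oxygen.

Fallback with known chemistry: starting from 8 and 9, the annulation is promoted with a stoichiometric amount of SnCl4 in CH2Cl2 at −78 °C, which is the known racemic form of the reaction. The diastereomer with the chain trans to the acetate arm is separated by chromatography. It would be obtained as an equimolar mixture of 11 and its mirror image, methyl 2-[(3S,5R)-3,5-dimethyl-5-(oct-7-yn-1-yl)-1,2-dioxolan-3-yl]acetate F1. This mixture is resolved by preparative chromatography on a chiral stationary phase, and the route is rejoined at 11.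

**Step 8.** The zirconium hydride may reduce the O–O bond or the methyl ester in competition with hydrometallation. The doubly allylic position makes the product prone to double-bond migration and autoxidation during coupling and isolation. Fallback: starting from 11, the alkyne is hydroborated with pinacolborane under catalysis by dicyclohexylborane to give the isolable (E)-alkenyl pinacol boronate F2. Suzuki–Miyaura coupling of F2 with 14 (Pd(PPh3)4, aqueous K3PO4, THF, rt) rejoins the route at 17 without any metal hydride of the early transition metals.

**Step 3.** Once the alkene is consumed, ozone may attack the terminal alkyne, and the hydroperoxy ketal may decompose on concentration. Fallback without ozone: starting from 5, Lemieux–Johnson cleavage (catalytic OsO4, NaIO4, 2,6-lutidine, dioxane–water) would give dec-9-yn-2-one F3. This is converted with trimethyl orthoformate and catalytic acid in methanol into 9,9-dimethoxydec-1-yne F4. Acid-catalysed exchange of one methoxy group of F4 with ethereal hydrogen peroxide, stopped after the first substitution, rejoins the route at 7.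

**Step 7 (with step 6).** The Z alkene may migrate into conjugation at the aldehyde stage, and E selectivity in the iodo-olefination may be incomplete; the geometric isomers of 14 are hard to separate. Fallback with the coupling roles exchanged: starting from 13, the boron variant of the Takai olefination (2-(dichloromethyl)-4,4,5,5-tetramethyl-1,3,2-dioxaborolane, CrCl2, LiI, THF) is expected to be more E-selective and would give the (1E,4Z)-dienyl pinacol boronate F5. In parallel, 11 is hydrozirconated and the alkenylzirconium is quenched with iodine to give the (E)-vinyl iodide F6. Suzuki–Miyaura coupling of F5 with F6 (Pd(PPh3)4, aqueous K3PO4, THF) rejoins the route at 17.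

## Further compounds

F1 | step 5 | methyl 2-[(3S,5R)-3,5-dimethyl-5-(oct-7-yn-1-yl)-1,2-dioxolan-3-yl]acetate (mirror image of 11) | C#CCCCCCC[C@]1(C)C[C@@](C)(CC(=O)OC)OO1
F2 | step 8 | methyl 2-[(3R,5S)-3,5-dimethyl-5-[(E)-8-(4,4,5,5-tetramethyl-1,3,2-dioxaborolan-2-yl)oct-7-en-1-yl]-1,2-dioxolan-3-yl]acetate | CC1(C)OB(/C=C/CCCCCC[C@@]2(C)C[C@](C)(CC(=O)OC)OO2)OC1(C)C
F3 | step 3 | dec-9-yn-2-one | CC(=O)CCCCCCC#C
F4 | step 3 | 9,9-dimethoxydec-1-yne | COC(C)(OC)CCCCCCC#C
F5 | step 7 | 2-[(1E,4Z)-hepta-1,4-dien-1-yl]-4,4,5,5-tetramethyl-1,3,2-dioxaborolane | CC/C=C\C/C=C/B1OC(C)(C)C(C)(C)O1
F6 | step 7 | methyl 2-[(3R,5S)-5-[(E)-8-iodooct-7-en-1-yl]-3,5-dimethyl-1,2-dioxolan-3-yl]acetate | I/C=C/CCCCCC[C@@]1(C)C[C@](C)(CC(=O)OC)OO1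
A1 | alternative 1 | 3,5-dimethoxy-3,5-dimethyl-1,2-dioxolane (mixture of diastereomers) | COC1(C)CC(C)(OC)OO1
A2 | alternative 1 | 1-methoxy-1-(trimethylsilyloxy)ethene | C=C(OC)O[Si](C)(C)C
A3 | alternative 1 | dimethyl 2,2'-[(3R,5R)-3,5-dimethyl-1,2-dioxolane-3,5-diyl]diacetate | COC(=O)C[C@@]1(C)C[C@](C)(CC(=O)OC)OO1
A4 | alternative 2 | (2R,2'R)-2,2'-methylenebis(2-methyloxetane) | C[C@@]1(CCO1)C[C@@]2(C)CCO2
A5 | alternative 2 | hydrogen peroxide | OO
A6 | alternative 2 | trimethylsilyl trifluoromethanesulfonate | C[Si](C)(C)OS(=O)(=O)C(F)(F)F
A7 | alternative 2 | 2,2'-[(3S,5S)-3,5-dimethyl-1,2-dioxolane-3,5-diyl]di(ethan-1-ol) | OCC[C@@]1(C)C[C@](C)(CCO)OO1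
A8 | alternative 3 | O,O'-[(3S,5S,12E,14E,17Z)-1-[(tert-butyldimethylsilyl)oxy]-3,5-dimethylicosa-12,14,17-triene-3,5-diyl]bis(hydroxylamine) | CC/C=C\C/C=C/C=C/CCCCCC[C@](C)(ON)C[C@@](C)(ON)CCO[Si](C)(C)C(C)(C)C
A9 | alternative 3 | (diacetoxyiodo)benzene | CC(=O)OI(OC(C)=O)c1ccccc1
A10 | alternative 3 | (5S,7S)-5-[2-(tert-butyldimethylsilyloxy)ethyl]-5,7-dimethyl-7-[(7E,9E,12Z)-pentadeca-7,9,12-trien-1-yl]-6,7-dihydro-5H-1,4,2,3-dioxadiazepine | CC/C=C\C/C=C/C=C/CCCCCC[C@@]1(C)C[C@](C)(CCO[Si](C)(C)C(C)(C)C)ON=NO1
A11 | alternative 3 | tert-butyl{2-[(3S,5S)-3,5-dimethyl-5-[(7E,9E,12Z)-pentadeca-7,9,12-trien-1-yl]-1,2-dioxolan-3-yl]ethoxy}dimethylsilane | CC/C=C\C/C=C/C=C/CCCCCC[C@@]1(C)C[C@](C)(CCO[Si](C)(C)C(C)(C)C)OO1
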